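**Retrosynthetic overview**
1. Target 20 ⇐ ester hydrolysis and C19 aldehyde oxidation; the butenolide is bought as 3-bromofuran-2(5H)-one and joined at C12–C13 by Negishi coupling.
2. C4 quaternary centre ⇐ α-methylation of a C4 aldehyde on the face anti to the C10 methyl, then C8 equilibration.
3. Rings A and B ⇐ one enantioselective, redox-neutral radical bicyclisation of acyclic aldehyde 11: C4–C5 (ring A) first, C10–C9 (ring B) second, ended by reduction at C8.
4. 11 ⇐ Still–Gennari olefination (C8=C9, Z) ⇐ phosphonate alkylation (C7–C8) ⇐ copper-catalysed allyl–alkyl coupling (C1–C2) ⇐ allylic oxidation of 5-bromo-2-methylpent-2-ene (E-C10=C5).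

Numbering: labdane numbering throughout (ring A = C1–C5, C10; ring B = C5–C10; C11–C12 chain on C9; C17 on C8; C18/C19 on C4; β = face of the C10 methyl). The target is (4S,5R,8R,9S,10R).
Assumption: the (2S,5S)-imidazolidinone leaves open the same enamine face as in its known aldehyde α-functionalisations, which gives 4R in 12 and the natural antipode; if the sense proved opposite, the (2R,5R)-catalyst would be used.

**Route**

Step 1
Reactants: 1 5-bromo-2-methylpent-2-ene
Product: 2 (2E)-5-bromo-2-methylpent-2-en-1-ol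
Conditions: SeO2 (0.3 equiv), t-BuOOH, salicylic acid (cat.), CH2Cl2, rt
Reagents that add atoms: tert-butyl hydroperoxide CC(C)(C)OO (oxygen, relayed by SeO2)
Why: Sharpless-type SeO2 allylic oxidation (ene reaction, then [2,3]-sigmatropic shift) hydroxylates only the (E)-methyl of the trisubstituted alkene, which fixes the E geometry of the future C10=C5 bond.

Step 2
Reactants: 2 (2E)-5-bromo-2-methylpent-2-en-1-ol
Product: 3 (2E)-1,5-dibromo-2-methylpent-2-ene
Conditions: PBr3 (0.4 equiv), Et2O, −10 to 0 °C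
Reagents that add atoms: phosphorus tribromide BrP(Br)Br
Why: SN2 bromination of a primary allylic alcohol with PBr3 proceeds without allylic transposition and keeps the E alkene.

Step 3
Reactants: 3 (2E)-1,5-dibromo-2-methylpent-2-ene; 4 4-chloro-1,1-dimethoxybutane
Product: 6 (6E)-9-bromo-1,1-dimethoxy-6-methylnon-6-ene, via (4,4-dimethoxybutyl)magnesium chloride 5 (not isolated)
Conditions: 4, Mg, THF, 50 °C; then 3, Li2CuCl4 (5 mol%), THF, −78 to −20 °C
Reagents that add atoms: none
Why: Kochi-type copper-catalysed Grignard coupling takes the allylic bromide by direct (α) substitution far faster than the primary alkyl bromide, so C1–C2 forms with the E alkene and the C7 bromide intact.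

Step 4
Reactants: 6 (6E)-9-bromo-1,1-dimethoxy-6-methylnon-6-ene; 7 methyl 2-[bis(2,2,2-trifluoroethoxy)phosphoryl]acetate
Product: 8 methyl (5E)-2-[bis(2,2,2-trifluoroethoxy)phosphoryl]-11,11-dimethoxy-6-methylundec-5-enoate
Conditions: 7 (1.5 equiv), NaH, DMF, 0 °C; then 6, NaI (0.2 equiv), 50 °C
Reagents that add atoms: none
Why: SN2 C-alkylation of the stabilised phosphonoacetate anion (bromide activated in situ by Finkelstein exchange) forms C7–C8; the new stereocentre is racemic and is removed in step 5.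

Step 5
Reactants: 8 methyl (5E)-2-[bis(2,2,2-trifluoroethoxy)phosphoryl]-11,11-dimethoxy-6-methylundec-5-enoate; 9 3-[(tert-butyldimethylsilyl)oxy]propanal
Product: 11 methyl (2Z)-5-[(tert-butyldimethylsilyl)oxy]-2-[(3E)-4-methyl-9-oxonon-3-en-1-yl]pent-2-enoate, via dimethyl acetal 10 (not isolated)
Conditions: KN(SiMe3)2, 18-crown-6, THF, −78 °C; then 9; then 5% aq. oxalic acid, THF, 0 °C to rt (20 min)
Reagents that add atoms: water O
Why: Still–Gennari olefination gives the Z trisubstituted enoate (CO2Me cis to C11), and brief mild acid then hydrolyses the dimethyl acetal much faster than the primary silyl ether.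

Step 6
Reactants: 11 methyl (2Z)-5-[(tert-butyldimethylsilyl)oxy]-2-[(3E)-4-methyl-9-oxonon-3-en-1-yl]pent-2-enoate
Product: 12 methyl 4α-formyl-10β-methyl-9β-[2-(tert-butyldimethylsilyloxy)ethyl]-trans-decalin-8β-carboxylate
Conditions: (2S,5S)-5-benzyl-2-tert-butyl-3-methylimidazolidin-4-one·CF3CO2H (20 mol%), Ir(Fmppy)2(dtbbpy)PF6 (1 mol%), H2O (3 equiv), DME (0.02 M), blue LEDs, 0 °C, degassed
Reagents that add atoms: none
Why: Proposed new method: photoexcited trivalent iridium oxidises the chiral (E)-enamine of 11 to its 3π-electron radical cation, which closes ring A 6-endo onto C5 of the electron-rich C5=C10 alkene, the nucleophilic tertiary C10 radical closes ring B 6-endo onto C9 (β-carbon of the Z enoate), and only the electrophilic C8 α-ester radical can be reduced by divalent iridium to the enolate and protonated, so the cascade is redox-neutral; the imidazolidinone sets C4 and, through the chair–chair transition state, the absolute configuration of C5, C10 and C9 (E alkene gives the trans fusion, Z enoate puts C11 equatorial), and protonation at C8 from the open α-face gives mainly the 8β ester, corrected in step 7; the closest known reactions are the organo-SOMO polyene cyclisation over alternating electron-rich and electron-poor alkenes (run with stoichiometric divalent copper), the photoredox–enamine hydroalkylation of aldehydes with alkenes, and the reductive end of photoredox Giese additions.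

Step 7
Reactants: 12 methyl 4α-formyl-10β-methyl-9β-[2-(tert-butyldimethylsilyloxy)ethyl]-trans-decalin-8β-carboxylate
Product: 14 methyl 4β-formyl-4α,10β-dimethyl-9β-[2-(tert-butyldimethylsilyloxy)ethyl]-trans-decalin-8α-carboxylate, via 8β-ester aldehyde 13 (not isolated)
Conditions: KOtBu (1.1 equiv), THF, −78 °C; MeI, −78 to 0 °C; evaporate; KOtBu (0.5 equiv), t-BuOH, 40 °C
Reagents that add atoms: iodomethane CI
Why: C-methylation of the aldehyde potassium enolate occurs on the α-face, anti to the 1,3-diaxial C10 methyl (4α-CH3, axial 4β-CHO), and base equilibration of the only remaining enolisable centre then moves the C8 ester to the equatorial 8α position, trans to the C9 chain.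

Step 8
Reactants: 14 methyl 4β-formyl-4α,10β-dimethyl-9β-[2-(tert-butyldimethylsilyloxy)ethyl]-trans-decalin-8α-carboxylate
Product: 15 methyl 9β-(2-bromoethyl)-4β-formyl-4α,10β-dimethyl-trans-decalin-8α-carboxylate
Conditions: Ph3PBr2 (1.5 equiv), CH2Cl2, 0 °C to rt
Reagents that add atoms: triphenylphosphine dibromide BrP(Br)(c1ccccc1)(c1ccccc1)c1ccccc1
Why: Ph3PBr2 converts a primary silyl ether directly into the bromide (oxyphosphonium formation, then SN2 by bromide), while the hindered non-enolisable aldehyde and the ester are left alone at this temperature.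

Step 9
Reactants: 15 methyl 9β-(2-bromoethyl)-4β-formyl-4α,10β-dimethyl-trans-decalin-8α-carboxylate; 16 3-bromofuran-2(5H)-one
Product: 18 methyl 4β-formyl-4α,10β-dimethyl-9β-[2-(2-oxo-2,5-dihydrofuran-3-yl)ethyl]-trans-decalin-8α-carboxylate, via alkylzinc bromide 17 (not isolated)
Conditions: Zn dust, iodine (cat.), DMA, 70 °C; decant; then 16, PdCl2(dppf) (5 mol%), 40 °C
Reagents that add atoms: none
Why: Negishi sp3–sp2 coupling: the alkylzinc bromide tolerates the ester and the hindered aldehyde and couples with the activated α-bromo enoate carbon of 16, which brings in the intact butenolide without any base.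

Step 10
Reactants: 18 methyl 4β-formyl-4α,10β-dimethyl-9β-[2-(2-oxo-2,5-dihydrofuran-3-yl)ethyl]-trans-decalin-8α-carboxylate
Product: 19 8α-(methoxycarbonyl)-4α,10β-dimethyl-9β-[2-(2-oxo-2,5-dihydrofuran-3-yl)ethyl]-trans-decalin-4β-carboxylic acid
Conditions: NaClO2, NaH2PO4, 2-methylbut-2-ene, t-BuOH/H2O, rt
Reagents that add atoms: sodium chlorite [Na+].[O-]Cl=O
Why: Pinnick oxidation converts the neopentyl aldehyde into the C19 acid under buffered conditions that leave the butenolide and the C8 centre untouched.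

Step 11
Reactants: 19 8α-(methoxycarbonyl)-4α,10β-dimethyl-9β-[2-(2-oxo-2,5-dihydrofuran-3-yl)ethyl]-trans-decalin-4β-carboxylic acid
Product: 20 (4S,5R,8R,9S,10R)-labd-13-en-16,15-olide-17,19-dioic acid (target CNP0478950.1)
Conditions: Me3SnOH (8 equiv), 1,2-dichloroethane, 80 °C; then 1 M HCl
Reagents that add atoms: trimethyltin hydroxide C[Sn](C)(C)O
Why: Me3SnOH hydrolyses the methyl ester under near-neutral conditions, so the base-sensitive butenolide is not isomerised (any opened lactone recloses on acidification) and the already thermodynamic C8 centre is kept.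

**Compound list**
1 | 5-bromo-2-methylpent-2-ene | CC(C)=CCCBr | starting material
2 | (2E)-5-bromo-2-methylpent-2-en-1-ol | OC/C(C)=C/CCBr | intermediate
3 | (2E)-1,5-dibromo-2-methylpent-2-ene | BrC/C(C)=C/CCBr | intermediate
4 | 4-chloro-1,1-dimethoxybutane | COC(CCCCl)OC | starting material
5 | (4,4-dimethoxybutyl)magnesium chloride | COC(CCC[Mg]Cl)OC | intermediate
6 | (6E)-9-bromo-1,1-dimethoxy-6-methylnon-6-ene | COC(OC)CCCC/C(C)=C/CCBr | intermediate
7 | methyl 2-[bis(2,2,2-trifluoroethoxy)phosphoryl]acetate | COC(=O)CP(=O)(OCC(F)(F)F)OCC(F)(F)F | starting material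
8 | methyl (5E)-2-[bis(2,2,2-trifluoroethoxy)phosphoryl]-11,11-dimethoxy-6-methylundec-5-enoate (racemic at C2) | COC(=O)C(CC/C=C(\C)CCCCC(OC)OC)P(=O)(OCC(F)(F)F)OCC(F)(F)F | intermediate
9 | 3-[(tert-butyldimethylsilyl)oxy]propanal | O=CCCO[Si](C)(C)C(C)(C)C | starting material
10 | methyl (2Z)-5-[(tert-butyldimethylsilyl)oxy]-2-[(3E)-9,9-dimethoxy-4-methylnon-3-en-1-yl]pent-2-enoate | COC(=O)/C(CC/C=C(\C)CCCCC(OC)OC)=C\CCO[Si](C)(C)C(C)(C)C | intermediate
11 | methyl (2Z)-5-[(tert-butyldimethylsilyl)oxy]-2-[(3E)-4-methyl-9-oxonon-3-en-1-yl]pent-2-enoate | COC(=O)/C(CC/C=C(\C)CCCCC=O)=C\CCO[Si](C)(C)C(C)(C)C | intermediate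
12 | methyl 4α-formyl-10β-methyl-9β-[2-(tert-butyldimethylsilyloxy)ethyl]-trans-decalin-8β-carboxylate (4β-H, 5α-H, 8α-H, 9α-H) | C[C@]12CCC[C@@H](C=O)[C@@H]1CC[C@H](C(=O)OC)[C@@H]2CCO[Si](C)(C)C(C)(C)C | intermediate
13 | methyl 4β-formyl-4α,10β-dimethyl-9β-[2-(tert-butyldimethylsilyloxy)ethyl]-trans-decalin-8β-carboxylate | C[C@]12CCC[C@](C)(C=O)[C@@H]1CC[C@H](C(=O)OC)[C@@H]2CCO[Si](C)(C)C(C)(C)C | intermediate
14 | methyl 4β-formyl-4α,10β-dimethyl-9β-[2-(tert-butyldimethylsilyloxy)ethyl]-trans-decalin-8α-carboxylate | C[C@]12CCC[C@](C)(C=O)[C@@H]1CC[C@@H](C(=O)OC)[C@@H]2CCO[Si](C)(C)C(C)(C)C | intermediate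
15 | methyl 9β-(2-bromoethyl)-4β-formyl-4α,10β-dimethyl-trans-decalin-8α-carboxylate | C[C@]12CCC[C@](C)(C=O)[C@@H]1CC[C@@H](C(=O)OC)[C@@H]2CCBr | intermediate
16 | 3-bromofuran-2(5H)-one | O=C1OCC=C1Br | starting material
17 | [2-(4β-formyl-8α-methoxycarbonyl-4α,10β-dimethyl-trans-decalin-9β-yl)ethyl]zinc bromide | C[C@]12CCC[C@](C)(C=O)[C@@H]1CC[C@@H](C(=O)OC)[C@@H]2CC[Zn]Br | intermediate
18 | methyl 4β-formyl-4α,10β-dimethyl-9β-[2-(2-oxo-2,5-dihydrofuran-3-yl)ethyl]-trans-decalin-8α-carboxylate | C[C@]12CCC[C@](C)(C=O)[C@@H]1CC[C@@H](C(=O)OC)[C@@H]2CCC1=CCOC1=O | intermediate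
19 | 8α-(methoxycarbonyl)-4α,10β-dimethyl-9β-[2-(2-oxo-2,5-dihydrofuran-3-yl)ethyl]-trans-decalin-4β-carboxylic acid | C[C@]12CCC[C@](C)(C(=O)O)[C@@H]1CC[C@@H](C(=O)OC)[C@@H]2CCC1=CCOC1=O | intermediate
20 | (4S,5R,8R,9S,10R)-labd-13-en-16,15-olide-17,19-dioic acid | C[C@]12CCC[C@](C)(C(=O)O)[C@@H]1CC[C@@H](C(=O)O)[C@@H]2CCC1=CCOC1=O | target

**Step count and risk**
Total step count: 11. Longest linear sequence: 11 steps (1 to 20); 4, 7, 9, 16 and the catalysts are bought.

The three steps most likely to fail: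

Step 6 (key bicyclisation). The cascade may stall at the C10 radical, or the C8 radical may not be reduced. The fallback sets out from 11 and uses the same imidazolidinone salt with stoichiometric Cu(OTf)2 (NaO2CCF3, i-PrCN/DME, rt). Here divalent copper captures the C8 radical and it leaves as the conjugated ring B alkene, methyl 4α-formyl-10β-methyl-9β-[2-(tert-butyldimethylsilyloxy)ethyl]-Δ7-octalin-8-carboxylate F1. Hydrogenation of F1 (H2, Pd/C, EtOAc) from the open α-face gives the 8β ester and rejoins the route at 12.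

Step 9 (Negishi coupling with the bromobutenolide). Zinc insertion next to the ester or the coupling at the α-bromo enoate may fail. The fallback sets out from 14. HF·pyridine (THF, 0 °C) gives the primary alcohol methyl 4β-formyl-9β-(2-hydroxyethyl)-4α,10β-dimethyl-trans-decalin-8α-carboxylate F2, and Dess–Martin periodinane gives the dialdehyde methyl 4β-formyl-4α,10β-dimethyl-9β-(2-oxoethyl)-trans-decalin-8α-carboxylate F3. Only the unhindered C12 aldehyde of F3 undergoes Horner–Wadsworth–Emmons reaction with diethyl (2-oxooxolan-3-yl)phosphonate (NaH, THF), giving the (E)-alkylidene lactone methyl 4β-formyl-4α,10β-dimethyl-9β-[(3E)-3-(2-oxooxolan-3-ylidene)propyl]-trans-decalin-8α-carboxylate F4. RhCl3·3H2O in EtOH at 80 °C then moves the exocyclic double bond into the ring (hydrometalation, β-hydride elimination) and rejoins the route at 18.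

Step 4 (alkylation of the trifluoroethyl phosphonate with an unactivated bromide). Elimination or low conversion is possible. The fallback sets out from 6. Mg in THF gives the Grignard reagent [(3E)-9,9-dimethoxy-4-methylnon-3-en-1-yl]magnesium bromide F5, and inverse addition to excess dimethyl oxalate at −78 °C gives the α-keto ester methyl (5E)-11,11-dimethoxy-6-methyl-2-oxoundec-5-enoate F6. A Wittig reaction of F6 with the unstabilised ylide from {3-[(tert-butyldimethylsilyl)oxy]propyl}triphenylphosphonium bromide F7 (from commercial (3-bromopropoxy)(tert-butyl)dimethylsilane and PPh3; NaN(SiMe3)2, THF, −78 °C) is expected to place the new chain cis to the ester. This rejoins the route at 10, which is hydrolysed to 11 as in step 5.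

**Further compounds**
F1 | step 6 | methyl 4α-formyl-10β-methyl-9β-[2-(tert-butyldimethylsilyloxy)ethyl]-Δ7-octalin-8-carboxylate | C[C@]12CCC[C@@H](C=O)[C@@H]1CC=C(C(=O)OC)[C@@H]2CCO[Si](C)(C)C(C)(C)C
F2 | step 9 | methyl 4β-formyl-9β-(2-hydroxyethyl)-4α,10β-dimethyl-trans-decalin-8α-carboxylate | C[C@]12CCC[C@](C)(C=O)[C@@H]1CC[C@@H](C(=O)OC)[C@@H]2CCO
F3 | step 9 | methyl 4β-formyl-4α,10β-dimethyl-9β-(2-oxoethyl)-trans-decalin-8α-carboxylate | C[C@]12CCC[C@](C)(C=O)[C@@H]1CC[C@@H](C(=O)OC)[C@@H]2CC=O
F4 | step 9 | methyl 4β-formyl-4α,10β-dimethyl-9β-[(3E)-3-(2-oxooxolan-3-ylidene)propyl]-trans-decalin-8α-carboxylate | C[C@]12CCC[C@](C)(C=O)[C@@H]1CC[C@@H](C(=O)OC)[C@@H]2C/C=C1\CCOC1=O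
F5 | step 4 | [(3E)-9,9-dimethoxy-4-methylnon-3-en-1-yl]magnesium bromide | COC(OC)CCCC/C(C)=C/CC[Mg]Br
F6 | step 4 | methyl (5E)-11,11-dimethoxy-6-methyl-2-oxoundec-5-enoate | COC(=O)C(=O)CC/C=C(\C)CCCCC(OC)OC
F7 | step 4 | {3-[(tert-butyldimethylsilyl)oxy]propyl}triphenylphosphonium bromide | CC(C)(C)[Si](C)(C)OCCC[P+](c1ccccc1)(c1ccccc1)c1ccccc1.[Br-]
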